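Q was the product to follow in the violet flask, with [E] at 5.0 mM at the start, and I drew its curve from both ends.

| flask | E | remark | time |
|---|---|---|---|
| violet | 5 mM | the very flask that is asked about, followed so far |  |
| red | 3.4 mM | run made earlier |  |
| flask | 5.0 mM |  | 3.0 min |

| run | time / s | Q / % | D / % | E / % |
|---|---|---|---|---|
| violet | 10.0 | 16 | 38 | 40 |
| violet | 15.0 | 22 | 43 | 32 |
| violet | 25.0 | 29 | 48 | 16 |
| violet | 40.0 | 36 | 48 | 18 |
| violet | 50.0 | 43 | 45 | 10 |
| red | 20.0 | 27 | 45 | 27 |
| red | 40.0 | 37 | 45 | 20 |
| red | 50.0 | 44 | 38 | 14 |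
| red | 80.0 | 57 | 32 | 12 |
| red | 90.0 | 55 | 31 | 8 |
| red | 120 | 65 | 26 | 12 |

(scatter of a reading: 2 percentage points)

1. amount of Q in percent of the E charged, at 20 s, 50 s, 2.0 min and 3.0 min

- a reading or a percentage of D counts all its forms, free or not
- a reading of E is of its free form alone

At the early end, violet E fell to 40% in 10.0 s, so I read a fast constant and its half-life:

fast constant = 0.0916 s⁻¹, half-life = 7.56 s

Q held 29.6% of the Q and D then read, so I put its starting slope at about 0.0271 s⁻¹ as a fraction of the charge. I placed the knee at 4 half-lives, near 30.2 s, between the violet D readings of 48% at 25.0 s and 48% at 40.0 s. At 20 s, still before the knee, I interpolated the violet readings to 25.5%.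

At the late end, I treated E and D as one pool, a pre-equilibrium. In the red run, what was not yet Q fell from 56.0% at 50.0 s to 35.0% at 120 s, which gives:

λ = 0.00671 s⁻¹

This is the drain constant, the fraction of what is not yet Q that becomes Q each second. Its half-life of 103 s is far longer than the fast one, so the two ends could be joined at a single point. The runs read 43% and 44% at 50.0 s, so I borrowed red's λ for violet, started from violet's reading and let the curve run toward 100%. If D kept its share of the pool, Q would cross D near 52.9 s.

Q at 2.0 min = 64.4%

Q at 3.0 min = 76.2%

The forecast, which saw “the pool draining slowly to Q”, gave 26%, 43%, 63% and 74%, its last two values lower than mine.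

The violet flask gave 27.1%, 40.6%, 61.5% and 72.8%, so the forecast held within its margin.

    E ⇌ D (K = 1.98, k = 0.0678 s⁻¹)
    E ⇌ Q (K = 26.0, k = 0.0294 s⁻¹)
    E + D ⇌ J, settled at all times (K = 82.0 L mol⁻¹)
    X ⇌ D, rate k4*(cs4 - [D]) while solid is left; crystals form when [D] > cs4 (solubility = 1.70 mM, k = 2.60 s⁻¹)

At 30.0 min Q in the violet flask stood at 89.5%, less than the 100% I had drawn. Started from the flask's 61.5% at 2.0 min, λ gives 74.3% at 3.0 min, where the flask stood at 72.8%.

The numbers in the tables stem from a simulated flask from invented constants; noise was put on by code.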